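## Analysis of the target

The target is a flavonol: a 4H-chromen-4-one in which benzo ring A is fused to pyranone ring C, with an unsubstituted phenyl ring B on C2. Ring C carries an enolic hydroxyl at C3 beside the C4 carbonyl. Ring A carries a free hydroxyl at C5 (hydrogen-bonded to the C4 carbonyl), a methyl ether at C7, a butanoate ester on O8 and one hydrogen at C6. There is no stereocentre and no double-bond geometry, so any stereocentre that appears on the way is transient and may be carried as a racemate or a mixture. The sensitive groups are the aryl butanoate, which hydroxide, alkoxide, amines on warming and hydride all cleave, and the electron-rich ring A, whose free C6–H is open to electrophiles. The difficulty lies less in the skeleton than in telling the oxygens apart: O7 methylated, O8 acylated, O3 and O5 free, on a 5,7,8-trioxygenated ring A that is harder to reach than the common 5,7 pattern. The strategy rests on the pair C3/C4 of ring C. The C3–OH/C4=O unit is the enol form of a chromane-3,4-dione, one oxidation level above an acyloin, and an acyloin C–C bond can be made from two aldehyde carbons once the polarity of one is reversed.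

## Retrosynthetic reasoning

**24 to 23.** The last operation should touch only the two oxygens beside the C4 carbonyl. The O3–benzyl and O5–methyl bonds are cut together, leading back to benzyl ether 23. A boron halide Lewis acid bound to the carbonyl reaches exactly these two ethers, while the O7 methyl ether and the O8 ester lie outside the chelate. The gain is an end game in which the ester never meets base, hydride or a nucleophile.

**23 to 21 and 22.** The O8–acyl bond is cut to phenol 21 and butanoyl chloride 22. The ester must come late because the hydride reduction, the amine-mediated ring closure and the carbonate alkylations earlier in the route would all destroy it. The forward acylation needs O8 to be the only free hydroxyl.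

**21 to 20, and 20 to 18 and 19.** Phenol 21 comes from allyl ether 20 by palladium-catalysed allyl transfer, and 20 from flavonol 18 and benzyl bromide 19. Allyl is chosen for O8 because it survives hydride, oxidants, amine and carbonate and leaves under neutral conditions that spare the benzyl ether. Benzyl is chosen for O3 because it falls in the same Lewis acid step as the O5 methyl group.

**18 to 16.** Flavonol 18 is the enol of dione 17, so it is traced to acyloin 16 by a two-electron oxidation. This adjustment removes both sp3 centres of 16, which is why neither its configuration nor the direction of its acyloin matters.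

**16 to 15 (the key disconnection).** The C3–C4 bond is cut, giving dialdehyde 15. The cut is placed there because both carbons are oxidised and adjacent, so the bond is the product of an acyl anion equivalent adding to an aldehyde. A cut at C4–C4a or O1–C2 would instead require a tetrasubstituted enol ether or a later oxygenation of C3. The gain is ring C with both oxygens in place from two identical functional groups. The forward reaction has to close a six-membered ring faster than the enolisable aldehyde undergoes aldol chemistry.

**15 to 14 to 13.** The two formyl groups are traced to diol 14 and then to ester aldehyde 13. Bringing both carbons to the alcohol level and oxidising them together avoids any need to distinguish an ester from an aldehyde in a partial reduction.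

**13 to 11 and 12.** The O1–C2 aryl ether bond is cut to salicylaldehyde 11 and bromo ester 12. The bromide is benzylic and alpha to an ester, so displacement by a phenoxide is easy, and 12 supplies ring B, C2 and C3 in one piece.

**11 to 9 and 10.** The C4–C4a bond is cut to phenol 9 and formaldehyde (as paraformaldehyde 10). Phenol 9 has one free ortho position, so a phenoxide-directed formylation can deliver the carbon only to the future C4a.

**9 to 8, and 8 to 6 and 7.** Phenol 9 is unmasked from acetal 8, which comes from phenol 6 and allyl bromide 7. The acetal on the neighbouring oxygen keeps the two catechol oxygens distinct: one becomes O8 (allylated), the other O1.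

**6 to 3 and 4.** The hydroxyl of 6 replaces the formyl carbon of aldehyde 3 by peracid oxidation with 4, through formate 5. Exchanging C–C for C–O at this position puts the third contiguous oxygen exactly where the 5,7,8 pattern needs it.

**3 to 1 and 2.** Aldehyde 3 is the methoxymethyl ether of commercial salicylaldehyde 1, made with chloromethyl methyl ether 2. The protection is needed so that the oxygen introduced next can be alkylated alone.

## Alternatives that were turned down

**Alternative 1:** Ring A is built last, by cutting C4a–C5 (and, one step earlier, C8–C8a), so that the benzo ring grows on a finished pyranone.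
- **Forward key step:** heating the 4-hydroxycyclobutenone A2 opens the four-membered ring to a vinylketene. Its ketene carbon closes onto the neighbouring pyranone C–H in a six-electron electrocyclisation, and tautomerisation gives hydroquinone A1. A2 would come from adding the C6-metallated pyranone A3 to the ketone carbonyl of semisquarate A4.
- **For:** the four-carbon unit fixes the position of every ring A substituent. A1 arrives with O5 and O8 free, O7 methylated and O3 benzylated, which is the differentiation the target needs. Acylation of O8 beside the chelated O5–H and a neutral hydrogenolysis would finish the synthesis. On end game and protecting-group economy this alternative is stronger than the chosen route.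
- **Against:** the nucleophile is a vinyl metal at C6 of a 4-pyranone, a ring that is itself a ketone and a Michael acceptor and carries a benzylic ether, so generating it is a real unknown. A3 needs several steps and A4 is a costly specialised reagent. A1 is a para-dihydroxy arene and should oxidise to the quinone in air.
- **Comparison:** the risk is spread over fragment synthesis, metallation and thermolysis. The chosen strategy pays with a longer protecting-group sequence but uses only routine steps around one mild catalytic step.

**Alternative 2:** The O1–C2 bond is cut, with C3 left as a carbon–iodine bond.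
- **Forward key step:** an electrophilic iodine reagent activates the alkyne of ynone A6. The phenolic oxygen attacks the phenyl-bearing alkyne carbon in a 6-endo-dig closure and gives 3-iodochromone A5.
- **For:** A6 is assembled convergently from an aryl carbonyl component and a terminal arylalkyne. The closure is fast, and the polarisation of the ynone favours the endo mode. The ring closure itself is probably more dependable than a benzoin, and on that point this alternative is stronger.
- **Against:** C3 ends up with iodine where the target has oxygen. Replacing a hindered vinylic iodide, flanked by a carbonyl and a phenyl group, with a hydroxyl costs one or two further steps of uncertain efficiency. Ring A, with its free C6–H between two methoxy groups, is a better partner for an iodonium ion than the alkyne, so ring iodination should compete. The acetal on O8 is exposed to the acid released. A6 needs the same tetraoxygenated arene, so nothing is saved in ring A.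
- **Comparison:** the chosen strategy forms C3 already bearing its oxygen and needs no electrophile that ring A could intercept.

**Alternative 3:** The C4–C4a bond is cut, with ring C closed by acylation of ring A.
- **Forward key step:** a perfluoroacyl anhydride converts acid A8 into a mixed anhydride, whose acyl group attacks the free position ortho to the aryl ether oxygen and gives chromone A7. A7 is identical with compound 20 of the route.
- **For:** the acylation is intramolecular on a highly activated ring with one reachable position, so its regiochemistry is secure. A8 would be made from phenol 9 of the route, and the alternative would reach 20 in about three steps where the chosen route needs seven. On step economy it is clearly stronger.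
- **Against:** A8 is a tetrasubstituted enol ether that must carry the carboxyl and aryloxy groups cis. It has to be made by addition–elimination of the hindered phenoxide of 9 on a fully substituted acceptor, with uncertain rate and geometry. The strongly acidic medium can protonate and hydrolyse the electron-rich enol ether, and the second free ring position can be acylated intermolecularly.
- **Comparison:** the chosen strategy offers precursors that are all reached by geometry-free, routine reactions, and a C3–C4 bond formed under nearly neutral catalytic conditions.

Key step: step 9

Remark: the target is achiral, so racemic 12 is used and the chiral intermediates 13 to 17 (and the fallback compounds) are carried as racemates or diastereomer mixtures; "allyl" means prop-2-en-1-yl.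

## Route

Step 1
Reactants: 1 2-hydroxy-4,6-dimethoxybenzaldehyde; 2 chloromethyl methyl ether
Product: 3 2,4-dimethoxy-6-(methoxymethoxy)benzaldehyde
Conditions: NaH, DMF, 0 °C; then 2, 0 °C → rt
Reagents that add atoms: 2 chloromethyl methyl ether, COCCl
Why: Williamson etherification of the sodium phenoxide with the reactive alpha-chloro ether; the acetal masks the oxygen that later becomes O1 and tolerates peracid, carbonate and the allylation.

Step 2
Reactants: 3 2,4-dimethoxy-6-(methoxymethoxy)benzaldehyde; 4 3-chloroperoxybenzoic acid (mCPBA)
Product: 6 2,4-dimethoxy-6-(methoxymethoxy)phenol, via aryl formate 5 (not isolated)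
Conditions: mCPBA, CH2Cl2, 0 °C → rt; aq. NaHCO3 wash; then K2CO3 (cat.), MeOH, rt
Reagents that add atoms: 4 3-chloroperoxybenzoic acid, OOC(=O)c1cccc(Cl)c1
Why: Baeyer–Villiger oxidation of the electron-rich benzaldehyde (Dakin-type): the aryl group, activated by ortho and para oxygen, migrates to the peroxy oxygen to give formate 5, which carbonate-catalysed methanolysis cleaves. It is run before any alkene is present, so the peracid has no competing substrate.

Step 3
Reactants: 6 2,4-dimethoxy-6-(methoxymethoxy)phenol; 7 allyl bromide
Product: 8 2-(allyloxy)-1,5-dimethoxy-3-(methoxymethoxy)benzene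
Conditions: allyl bromide, K2CO3, DMF, rt, under N2
Reagents that add atoms: 7 allyl bromide, C=CCBr
Why: Williamson etherification in a dipolar aprotic solvent, which favours O- over C-alkylation; the acetal on the neighbouring oxygen cannot migrate, so the two catechol oxygens stay distinct.

Step 4
Reactants: 8 2-(allyloxy)-1,5-dimethoxy-3-(methoxymethoxy)benzene
Product: 9 2-(allyloxy)-3,5-dimethoxyphenol
Conditions: HCl (cat.), MeOH, 50 °C
Reagents that add atoms: none
Why: Acid-catalysed transacetalisation transfers the methoxymethyl group to methanol as dimethoxymethane, which also keeps the oxocarbenium ion from alkylating the electron-rich ring; allyl and methyl aryl ethers are stable to these conditions.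

Step 5
Reactants: 9 2-(allyloxy)-3,5-dimethoxyphenol; 10 paraformaldehyde
Product: 11 3-(allyloxy)-2-hydroxy-4,6-dimethoxybenzaldehyde
Conditions: MgCl2, Et3N, (CH2O)n, MeCN, reflux; then aq. HCl
Reagents that add atoms: 10 paraformaldehyde (as formaldehyde), C=O
Why: Casnati–Skattebøl ortho-formylation: the magnesium phenoxide delivers formaldehyde through a six-membered chelate to the only free ortho position (C6 of 9), and a second equivalent of formaldehyde oxidises the benzylic alkoxide to the aldehyde. The other free ring position is para to the hydroxyl and is not reached by this mechanism.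

Step 6
Reactants: 11 3-(allyloxy)-2-hydroxy-4,6-dimethoxybenzaldehyde; 12 methyl 2-bromo-2-phenylacetate (racemic)
Product: 13 methyl 2-[2-(allyloxy)-6-formyl-3,5-dimethoxyphenoxy]-2-phenylacetate (racemic)
Conditions: K2CO3, DMF, rt
Reagents that add atoms: 12 methyl 2-bromo-2-phenylacetate, COC(=O)C(Br)c1ccccc1
Why: Williamson etherification: SN2 displacement of the activated benzylic alpha-bromo ester by the phenoxide forms the O1–C2 bond; room temperature limits enolisation of the product and aldol closure onto the ortho-formyl group.

Step 7
Reactants: 13 methyl 2-[2-(allyloxy)-6-formyl-3,5-dimethoxyphenoxy]-2-phenylacetate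
Product: 14 2-[2-(allyloxy)-6-(hydroxymethyl)-3,5-dimethoxyphenoxy]-2-phenylethan-1-ol (racemic)
Conditions: LiAlH4, THF, 0 °C; then H2O, aq. NaOH
Reagents that add atoms: none
Why: LiAlH4 reduction takes the ester and the aryl aldehyde to primary alcohols, bringing both carbons to one oxidation level; the allyl and aryl ethers are inert, and the basic work-up protects the acid-sensitive benzylic alcohol.

Step 8
Reactants: 14 2-[2-(allyloxy)-6-(hydroxymethyl)-3,5-dimethoxyphenoxy]-2-phenylethan-1-ol
Product: 15 3-(allyloxy)-4,6-dimethoxy-2-(2-oxo-1-phenylethoxy)benzaldehyde (racemic)
Conditions: Dess–Martin periodinane (2.5 equiv), pyridine, CH2Cl2, 0 °C → rt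
Reagents that add atoms: none
Why: Dess–Martin oxidation of both primary alcohols; a chloride-free, nearly neutral oxidant is chosen because the 2,4,6-trioxygenated benzylic alcohol ionises readily under activated-sulfoxide conditions and the alpha-aryloxy aldehyde enolises easily. Crude 15 is taken on without chromatography.

Step 9
Reactants: 15 3-(allyloxy)-4,6-dimethoxy-2-(2-oxo-1-phenylethoxy)benzaldehyde
Product: 16 8-(allyloxy)-3-hydroxy-5,7-dimethoxy-2-phenylchroman-4-one (racemic, mixture of 2,3-cis and 2,3-trans)
Conditions: 3-benzyl-5-(2-hydroxyethyl)-4-methylthiazolium chloride (20 mol %), Et3N (0.5 equiv), degassed EtOH, 0.02 M, 60 °C, Ar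
Reagents that add atoms: none
Why: Et3N deprotonates the thiazolium salt to the carbene, which adds to one formyl carbon and after proton transfer gives the Breslow enaminol, an acyl anion equivalent; this attacks the second formyl group across the aryl ether tether, and collapse of the adduct releases the carbene and leaves the C3–C4 bond. The closest known reaction type is the carbene-catalysed intramolecular crossed benzoin, which converts ortho-tethered aryl aldehyde–carbonyl pairs into 3-hydroxychroman-4-ones and dialdehydes into cyclic acyloins. Ring C closes in a 6-exo-trig mode, the attacked C=O lying outside the forming ring in either regiochemical sense. The one new stereocentre, the carbinol carbon, is set relative to C2 only by the substrate and by equilibration (the diequatorial 2,3-trans isomer should be favoured), and no control is needed because both centres become sp2 in step 10. The step needs chemoselectivity for cyclising benzoin over aldol and over intermolecular benzoin: the weak amine base keeps the enolate concentration low and high dilution favours ring closure. The only aldol open to the substrate gives a dihydrobenzofuranol with a quaternary carbon that cannot dehydrate, so it should revert. Regiochemistry is not critical: if the carbene engages the unhindered aliphatic aldehyde first, the isomer with the carbonyl at C3 and the hydroxyl at C4 shares its enediol with 16, should equilibrate to the conjugated aryl ketone, and in any case is oxidised to the same flavonol.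

Step 10
Reactants: 16 8-(allyloxy)-3-hydroxy-5,7-dimethoxy-2-phenylchroman-4-one
Product: 18 8-(allyloxy)-3-hydroxy-5,7-dimethoxy-2-phenyl-4H-chromen-4-one, via chromane-3,4-dione 17 (not isolated)
Conditions: Cu(OAc)2 (2.2 equiv), AcOH/H2O, 80 °C
Reagents that add atoms: none
Why: Divalent copper oxidises the alpha-hydroxy ketone through its enediol to the 3,4-dione 17 (the classical benzoin-to-benzil oxidation), which tautomerises at once to the 3-hydroxychromone. Both stereocentres of 16 and both acyloin regioisomers converge here.

Step 11
Reactants: 18 8-(allyloxy)-3-hydroxy-5,7-dimethoxy-2-phenyl-4H-chromen-4-one; 19 benzyl bromide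
Product: 20 8-(allyloxy)-3-(benzyloxy)-5,7-dimethoxy-2-phenyl-4H-chromen-4-one
Conditions: BnBr, K2CO3, DMF, 50 °C
Reagents that add atoms: 19 benzyl bromide, BrCc1ccccc1
Why: Williamson etherification of the acidic enolic 3-hydroxyl, the only free hydroxyl in 18; the benzyl ether masks O3 during the later acylation of O8.

Step 12
Reactants: 20 8-(allyloxy)-3-(benzyloxy)-5,7-dimethoxy-2-phenyl-4H-chromen-4-one
Product: 21 3-(benzyloxy)-8-hydroxy-5,7-dimethoxy-2-phenyl-4H-chromen-4-one
Conditions: Pd(PPh3)4 (5 mol %), morpholine, THF, rt
Reagents that add atoms: none
Why: Tsuji–Trost deallylation: zerovalent palladium ionises the allyl aryl ether to a pi-allyl complex and morpholine captures the allyl group; the benzyl ether, methyl ethers and chromone are untouched.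

Step 13
Reactants: 21 3-(benzyloxy)-8-hydroxy-5,7-dimethoxy-2-phenyl-4H-chromen-4-one; 22 butanoyl chloride
Product: 23 3-(benzyloxy)-5,7-dimethoxy-4-oxo-2-phenyl-4H-chromen-8-yl butanoate
Conditions: butanoyl chloride, Et3N, DMAP (cat.), CH2Cl2, 0 °C → rt
Reagents that add atoms: 22 butanoyl chloride, CCCC(Cl)=O
Why: DMAP-catalysed acylation of the only free hydroxyl; the hindered O8 phenol reacts through the acylpyridinium ion.

Step 14
Reactants: 23 3-(benzyloxy)-5,7-dimethoxy-4-oxo-2-phenyl-4H-chromen-8-yl butanoate
Product: 24 3,5-dihydroxy-7-methoxy-4-oxo-2-phenyl-4H-chromen-8-yl butanoate (target)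
Conditions: BCl3 (5 equiv), pentamethylbenzene, CH2Cl2, −78 → 0 °C; then H2O
Reagents that add atoms: none
Why: Lewis acid ether cleavage: BCl3 bound to the C4 carbonyl cleaves the peri O5 methyl ether through a six-membered chelate and removes the O3 benzyl group, whose cation pentamethylbenzene traps before it can alkylate C6. The O7 methyl ether and the aryl ester lie outside the chelate and are expected to survive at or below 0 °C.

## Compound list

1 | 2-hydroxy-4,6-dimethoxybenzaldehyde | COc1cc(O)c(C=O)c(OC)c1 | starting material
2 | chloromethyl methyl ether | COCCl | starting material
3 | 2,4-dimethoxy-6-(methoxymethoxy)benzaldehyde | COCOc1cc(OC)cc(OC)c1C=O | intermediate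
4 | 3-chloroperoxybenzoic acid (mCPBA) | OOC(=O)c1cccc(Cl)c1 | starting material
5 | 2,4-dimethoxy-6-(methoxymethoxy)phenyl formate | COCOc1cc(OC)cc(OC)c1OC=O | intermediate (not isolated)
6 | 2,4-dimethoxy-6-(methoxymethoxy)phenol | COCOc1cc(OC)cc(OC)c1O | intermediate
7 | allyl bromide (3-bromoprop-1-ene) | C=CCBr | starting material
8 | 2-(allyloxy)-1,5-dimethoxy-3-(methoxymethoxy)benzene | C=CCOc1c(OC)cc(OC)cc1OCOC | intermediate
9 | 2-(allyloxy)-3,5-dimethoxyphenol | C=CCOc1c(O)cc(OC)cc1OC | intermediate
10 | paraformaldehyde (as formaldehyde) | C=O | starting material
11 | 3-(allyloxy)-2-hydroxy-4,6-dimethoxybenzaldehyde | C=CCOc1c(O)c(C=O)c(OC)cc1OC | intermediate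
12 | methyl 2-bromo-2-phenylacetate (racemic) | COC(=O)C(Br)c1ccccc1 | starting material
13 | methyl 2-[2-(allyloxy)-6-formyl-3,5-dimethoxyphenoxy]-2-phenylacetate (racemic) | COC(=O)C(Oc1c(C=O)c(OC)cc(OC)c1OCC=C)c1ccccc1 | intermediate
14 | 2-[2-(allyloxy)-6-(hydroxymethyl)-3,5-dimethoxyphenoxy]-2-phenylethan-1-ol (racemic) | OCC(Oc1c(CO)c(OC)cc(OC)c1OCC=C)c1ccccc1 | intermediate
15 | 3-(allyloxy)-4,6-dimethoxy-2-(2-oxo-1-phenylethoxy)benzaldehyde (racemic) | O=CC(Oc1c(C=O)c(OC)cc(OC)c1OCC=C)c1ccccc1 | intermediate
16 | 8-(allyloxy)-3-hydroxy-5,7-dimethoxy-2-phenylchroman-4-one (racemic, diastereomer mixture) | C=CCOc1c(OC)cc(OC)c2c1OC(c1ccccc1)C(O)C2=O | intermediate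
17 | 8-(allyloxy)-5,7-dimethoxy-2-phenylchromane-3,4-dione (racemic) | C=CCOc1c(OC)cc(OC)c2c1OC(c1ccccc1)C(=O)C2=O | intermediate (not isolated)
18 | 8-(allyloxy)-3-hydroxy-5,7-dimethoxy-2-phenyl-4H-chromen-4-one | C=CCOc1c(OC)cc(OC)c2c(=O)c(O)c(-c3ccccc3)oc12 | intermediate
19 | benzyl bromide | BrCc1ccccc1 | starting material
20 | 8-(allyloxy)-3-(benzyloxy)-5,7-dimethoxy-2-phenyl-4H-chromen-4-one | C=CCOc1c(OC)cc(OC)c2c(=O)c(OCc3ccccc3)c(-c3ccccc3)oc12 | intermediate
21 | 3-(benzyloxy)-8-hydroxy-5,7-dimethoxy-2-phenyl-4H-chromen-4-one | COc1cc(OC)c2c(=O)c(OCc3ccccc3)c(-c3ccccc3)oc2c1O | intermediate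
22 | butanoyl chloride | CCCC(Cl)=O | starting material
23 | 3-(benzyloxy)-5,7-dimethoxy-4-oxo-2-phenyl-4H-chromen-8-yl butanoate | CCCC(=O)Oc1c(OC)cc(OC)c2c(=O)c(OCc3ccccc3)c(-c3ccccc3)oc12 | intermediate
24 | 3,5-dihydroxy-7-methoxy-4-oxo-2-phenyl-4H-chromen-8-yl butanoate | CCCC(=O)Oc1c(OC)cc(O)c2c(=O)c(O)c(-c3ccccc3)oc12 | target

## Step count and least certain steps

Total step count: 14. Longest linear sequence: 14 steps, from 1 to 24; all other inputs are commercial reagents.

**Step 9 (key step).** The cyclisation may lose to base-mediated enolisation and aldol or oligomerisation of the dialdehyde. The hindered, electron-rich aryl aldehyde may also be engaged too slowly, which would allow intermolecular benzoin or oxidation of the Breslow intermediate by adventitious oxygen. The fallback joins the same two carbons reductively and sets out from 15. SmI2 (divalent samarium) in THF with t-BuOH at −78 °C should reduce the more easily reduced aryl aldehyde to its ketyl, which adds to the neighbouring formyl group and gives 8-(allyloxy)-5,7-dimethoxy-2-phenylchromane-3,4-diol F1 as a diastereomer mixture. Oxidation of both carbinols with 2-iodoxybenzoic acid in DMSO, which takes 1,2-diols to 1,2-diones without C–C cleavage, gives dione 17 and so flavonol 18, where the route is rejoined.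

**Step 8.** The electron-rich benzylic alcohol may ionise in the acid released by the oxidant and give ethers or oligomers, and the alpha-aryloxy aldehyde may enolise, hydrate or undergo aldol reaction during isolation. The fallback avoids the benzylic alcohol and the double oxidation; it sets out from 13 and returns at 15. The aryl aldehyde of 13 is masked with HC(OMe)3 in MeOH and catalytic pyridinium p-toluenesulfonate as methyl 2-[2-(allyloxy)-6-(dimethoxymethyl)-3,5-dimethoxyphenoxy]-2-phenylacetate F2. i-Bu2AlH at −78 °C reduces the alpha-aryloxy ester only to the aldehyde stage, through a chelated tetrahedral intermediate, and gives 2-[2-(allyloxy)-6-(dimethoxymethyl)-3,5-dimethoxyphenoxy]-2-phenylacetaldehyde F3. Brief treatment with dilute aqueous acid then releases the very labile electron-rich acetal and gives 15.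

**Step 14.** Chemoselectivity may fail when the O5 demethylation is pushed: the butanoate or the O7 methyl ether may be cleaved, or the benzyl cation may alkylate C6. The fallback separates the two ether cleavages, sets out from 23 and returns at 24. Hydrogenolysis (H2, Pd/C, EtOAc) removes only the benzyl group and gives 3-hydroxy-5,7-dimethoxy-4-oxo-2-phenyl-4H-chromen-8-yl butanoate F4. The peri methyl ether is then cleaved under chelation control with AlCl3 in MeCN, which acts on the ether held against the C4 carbonyl, to give 24.

**Step 6.** Under carbonate the product's doubly activated C–H may enolise and close onto the ortho-formyl group in an aldol reaction, or the hindered, hydrogen-bonded phenoxide may alkylate slowly. The fallback is a base-free Mitsunobu etherification that sets out from 11 and returns at 13: 11, racemic methyl mandelate, PPh3 and diisopropyl azodicarboxylate in THF give 13 directly. No compound outside the list is made (F0).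

## Further compounds

F1 | step 9 | 8-(allyloxy)-5,7-dimethoxy-2-phenylchromane-3,4-diol (diastereomer mixture) | C=CCOc1c(OC)cc(OC)c2c1OC(c1ccccc1)C(O)C2O
F2 | step 8 | methyl 2-[2-(allyloxy)-6-(dimethoxymethyl)-3,5-dimethoxyphenoxy]-2-phenylacetate (racemic) | COC(=O)C(Oc1c(C(OC)OC)c(OC)cc(OC)c1OCC=C)c1ccccc1
F3 | step 8 | 2-[2-(allyloxy)-6-(dimethoxymethyl)-3,5-dimethoxyphenoxy]-2-phenylacetaldehyde (racemic) | O=CC(Oc1c(C(OC)OC)c(OC)cc(OC)c1OCC=C)c1ccccc1
F4 | step 14 | 3-hydroxy-5,7-dimethoxy-4-oxo-2-phenyl-4H-chromen-8-yl butanoate | CCCC(=O)Oc1c(OC)cc(OC)c2c(=O)c(O)c(-c3ccccc3)oc12
F0 | step 6 | none | none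
A1 | alternative 1 | 3-(benzyloxy)-5,8-dihydroxy-7-methoxy-2-phenyl-4H-chromen-4-one | COc1cc(O)c2c(=O)c(OCc3ccccc3)c(-c3ccccc3)oc2c1O
A2 | alternative 1 | 4-[5-(benzyloxy)-4-oxo-6-phenyl-4H-pyran-2-yl]-4-hydroxy-3-methoxycyclobut-2-en-1-one (racemic) | COC1=CC(=O)C1(O)c1cc(=O)c(OCc2ccccc2)c(-c2ccccc2)o1
A3 | alternative 1 | 3-(benzyloxy)-2-phenyl-4H-pyran-4-one | O=c1ccoc(-c2ccccc2)c1OCc1ccccc1
A4 | alternative 1 | 3-methoxycyclobut-3-ene-1,2-dione | COC1=CC(=O)C1=O
A5 | alternative 2 | 3-iodo-5,7-dimethoxy-8-(methoxymethoxy)-2-phenyl-4H-chromen-4-one | COCOc1c(OC)cc(OC)c2c(=O)c(I)c(-c3ccccc3)oc12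
A6 | alternative 2 | 1-[2-hydroxy-4,6-dimethoxy-3-(methoxymethoxy)phenyl]-3-phenylprop-2-yn-1-one | COCOc1c(OC)cc(OC)c(C(=O)C#Cc2ccccc2)c1O
A7 | alternative 3 | 8-(allyloxy)-3-(benzyloxy)-5,7-dimethoxy-2-phenyl-4H-chromen-4-one | C=CCOc1c(OC)cc(OC)c2c(=O)c(OCc3ccccc3)c(-c3ccccc3)oc12
A8 | alternative 3 | (E)-3-[2-(allyloxy)-3,5-dimethoxyphenoxy]-2-(benzyloxy)-3-phenylprop-2-enoic acid | OC(=O)/C(OCc1ccccc1)=C(/c1ccccc1)Oc1cc(OC)cc(OC)c1OCC=C
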